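Locants (daucane): C1 quaternary fusion carbon, C2/C3 ring CH2, C4 carbinol carbon, C5 fusion CH, C6 acyloxy carbon, C7 CH2, C8=C9 alkene, C10 ketone; β is the face of the C1 methyl group. End game: 6‑O‑aroylation and desilylation, with C4–OH coming from hydride opening (at C3) of a 3β,4β‑epoxide.
Key disconnection: C1–C2 and C3–C4 of the cyclopentane are cut together. A monocyclic C1 dienolate carrying the C4 isobutyryl ketone on C5 is bridged by CH2=CH–S+Ph2 (C2 electrophilic, C3 nucleophilic as the ylide).
Enabling feature: C1 of the five‑membered ring is the α‑carbon of the C10 ketone of the seven‑membered ring, and C4, on the neighbouring fusion carbon C5, is a tertiary carbinol carbon. This gives a 1,4‑dioxygenated C10–C1–C5–C4 array (γ‑oxo enolate) whose ends are exactly two CH2 groups (C2, C3) apart. The ring closes at C3–C4, away from the fusion bond, so the trans C1/C5 relationship can be set beforehand by anti addition.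
The γ‑oxo enolate is stored as a silyl dienol ether, made by carbonylative conjugate addition of iPr2Zn/CO to (S)‑4‑silyloxy‑2,6‑dimethylcyclohepta‑2,6‑dienone. That dienone comes from a chloro(methyl)carbene ring expansion of (S)‑5‑silyloxy‑3‑methylcyclohexenone, itself from a catalytic desymmetrising aldol condensation of an achiral heptane‑2,6‑dione.
Ring order: six‑membered ring (step 3), expanded to the seven‑membered ring (step 5), then the five‑membered ring last (step 7, together with a temporary oxirane that step 8 removes).

Key step: step 7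

Assumption: of the two pseudo‑enantiomeric cinchona primary amines, the quinine‑derived one is taken to give (S)‑4. If the sense of induction is opposite, the quinidine‑derived catalyst is used.

Step 1
Reactants: 1 hepta-1,6-dien-4-ol
Product: 2 tert-butyl(hepta-1,6-dien-4-yloxy)dimethylsilane
Conditions: TBSCl, imidazole, DMF, rt
Reagents that add atoms: tert-butyldimethylsilyl chloride, CC(C)(C)[Si](C)(C)Cl
Why: Imidazole-promoted silylation of the secondary alcohol should be routine, and the carbinol carbon stays prochiral, so no stereocentre is involved.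

Step 2
Reactants: 2 tert-butyl(hepta-1,6-dien-4-yloxy)dimethylsilane
Product: 3 4-(tert-butyldimethylsilyloxy)heptane-2,6-dione
Conditions: PdCl2 (10 mol %), CuCl, O2 (1 atm), DMF/H2O, rt
Reagents that add atoms: water, O
Why: A twofold Wacker–Tsuji oxidation should turn both terminal alkenes Markovnikov-selectively into methyl ketones (O2 as terminal oxidant), the homoallylic silyl ether is tolerated, and the product remains achiral.

Step 3
Reactants: 3 4-(tert-butyldimethylsilyloxy)heptane-2,6-dione
Product: 4 (S)-5-(tert-butyldimethylsilyloxy)-3-methylcyclohex-2-en-1-one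
Conditions: 9-amino-9-deoxy-epi-quinine (20 mol %), AcOH (60 mol %), toluene, −15 °C
Reagents that add atoms: none
Why: This is a primary-amine (enamine) catalysed, enantiogroup-differentiating 6-enolexo intramolecular aldol condensation, a known desymmetrisation of 4-substituted heptane-2,6-diones; the catalyst chooses which enantiotopic acetonyl arm becomes the enamine and so fixes the silyloxy carbon (future C6) as S.

Step 4
Reactants: 4 (S)-5-(tert-butyldimethylsilyloxy)-3-methylcyclohex-2-en-1-one
Product: 5 (S)-1-(tert-butyldimethylsilyloxy)-5-methyl-3-(trimethylsilyloxy)cyclohexa-2,4-diene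
Conditions: LDA, TMSCl (in situ quench), THF, −78 °C
Reagents that add atoms: chlorotrimethylsilane, C[Si](C)(C)Cl
Why: Kinetic α′-deprotonation of the enone with internal silyl trapping should give the cross-conjugated 2-silyloxydiene, the low temperature suppresses β-elimination of the silyloxy group, and C6 is untouched.

Step 5
Reactants: 5 (S)-1-(tert-butyldimethylsilyloxy)-5-methyl-3-(trimethylsilyloxy)cyclohexa-2,4-diene, 6 1,1-dichloroethane
Product: 8 (S)-4-(tert-butyldimethylsilyloxy)-2,6-dimethylcyclohepta-2,6-dien-1-one, via chlorocyclopropane 7 (not isolated)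
Conditions: n-BuLi, Et2O, −40 °C; then toluene, Et3N (cat.), 90 °C
Reagents that add atoms: none
Why: In this halocarbene one-carbon ring expansion, chloro(methyl)carbene adds to the most electron-rich (silyloxy-substituted) double bond, and the 1-silyloxy-7-chloro-7-methylnorcarene opens by cyclopropyl-to-allyl cation ring opening with loss of Me3SiCl; this inserts C1 with its methyl group and creates the seven-membered ring without touching C6.

Step 6
Reactants: 8 (S)-4-(tert-butyldimethylsilyloxy)-2,6-dimethylcyclohepta-2,6-dien-1-one, 9 diisopropylzinc, 10 carbon monoxide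
Product: 11 1-[(1S,7S)-7-(tert-butyldimethylsilyloxy)-2,5-dimethyl-3-(trimethylsilyloxy)cyclohepta-2,4-dien-1-yl]-2-methylpropan-1-one
Conditions: CO (1 atm), TMSCl, Pd2(dba)3 (2.5 mol %), THF, 0 °C → rt; non-aqueous work-up
Reagents that add atoms: chlorotrimethylsilane, C[Si](C)(C)Cl
Why: This is the Pd-catalysed carbonylative conjugate addition of a dialkylzinc to an enone: Pd(0)/Me3SiCl converts the β-unsubstituted C1=C5 enone (not the β-methylated C8=C9 one) into a 1-silyloxy-π-allyl complex on the face anti to the C6 silyloxy group, and transmetallation, CO insertion and reductive elimination place the isobutyryl group on C5 from that face (C5 S) while leaving the C10/C1 enolate regiospecifically masked as its silyl ether.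

Step 7
Reactants: 11 1-[(1S,7S)-7-(tert-butyldimethylsilyloxy)-2,5-dimethyl-3-(trimethylsilyloxy)cyclohepta-2,4-dien-1-yl]-2-methylpropan-1-one, 12 diphenyl(vinyl)sulfonium trifluoromethanesulfonate
Product: 15 (1S,3S,4R,5S,6S)-6-(tert-butyldimethylsilyloxy)-3,4-epoxydauc-8-en-10-one (trans-fused 5–7 bicycle; 3β,4β-oxirane; 6α-silyloxy), via caesium dienolate 13 (not isolated), via sulfonium ylide 14 (not isolated)
Conditions: CsF (anhydrous), MeCN/CH2Cl2, −40 °C → rt
Reagents that add atoms: none
Why: Proposed new method: fluoride cleaves only the enol Si–O bond of 11 and releases the cross-conjugated C1 dienolate 13 regiospecifically; 13 adds through C1 to the unhindered CH2 terminus of the vinylsulfonium salt to give ylide 14, whose carbanionic C3 attacks the C4 ketone and whose alkoxide then expels Ph2S, so that C1–C2, C3–C4 and C3–O are formed in one flask. The closest known reaction types are the fluoride-induced γ-oxo-enolate/vinylphosphonium cyclopentene annulation (Michael addition, then intramolecular Wittig reaction) and the epoxy-annulation of heteroatom-tethered ketones with vinylsulfonium salts; what is new is a plain ketone dienolate as the carbon nucleophile, building a quaternary centre. The cyclopentane closes by 5-exo-trig addition of C3 to the C4 carbonyl group, and the temporary oxirane closes by 3-exo-tet displacement of diphenyl sulfide. A(1,2) strain with the C1 methyl group holds the C5 isobutyryl group pseudo-axial on the β face, so C2 enters at C1 from the α face (vicinal anti-alkylation as in three-component enone couplings); this fixes C1 (S) and places C2 and C4 trans on the seven-membered ring before the ring closes at the remote C3–C4 bond, so the trans fusion is not opposed by the geometry of closure. At C4 the ylide attacks the ketone rotamer that keeps the isopropyl group next to H5 and away from the C6 silyloxy carbon, which puts oxygen on the β face (C4 R), and C3 follows because the oxirane can only be cis-fused. The step needs C- over O-alkylation and capture of 13 before proton transfer from C7, which the very high electrophilicity of 12, the slow enolate release by sparingly soluble CsF and the low basicity of the ylide should secure; it also needs C4 rather than C10 as acceptor, which holds because attack at C10 would require a four-membered ring.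

Step 8
Reactants: 15 (1S,3S,4R,5S,6S)-6-(tert-butyldimethylsilyloxy)-3,4-epoxydauc-8-en-10-one
Product: 16 6α-(tert-butyldimethylsilyloxy)dauc-8-ene-4β,10-diol (both C10 epimers)
Conditions: LiAlH4, THF, 0 → 50 °C; aqueous work-up
Reagents that add atoms: none
Why: SN2 hydride opening of the trisubstituted epoxide at the less substituted C3 keeps the tertiary C4–O bond and its configuration, the enone is reduced 1,2 at the same time, and the new C10 centre is inconsequential because step 9 removes it.

Step 9
Reactants: 16 6α-(tert-butyldimethylsilyloxy)dauc-8-ene-4β,10-diol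
Product: 17 4β-hydroxy-6α-(tert-butyldimethylsilyloxy)dauc-8-en-10-one
Conditions: Dess–Martin periodinane, CH2Cl2, rt
Reagents that add atoms: none
Why: Dess–Martin oxidation acts on the only oxidisable (secondary, allylic) alcohol and restores the C8=C9–C10=O enone, since the C4 alcohol is tertiary and C6 is protected.

Step 10
Reactants: 17 4β-hydroxy-6α-(tert-butyldimethylsilyloxy)dauc-8-en-10-one
Product: 18 4β,6α-dihydroxydauc-8-en-10-one
Conditions: HF·pyridine, THF/pyridine, 0 °C → rt
Reagents that add atoms: none
Why: Fluoride-mediated Si–O cleavage under weakly acidic conditions frees the C6 alcohol with retention and avoids base that could enolise the enone towards C7.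

Step 11
Reactants: 18 4β,6α-dihydroxydauc-8-en-10-one, 19 4-(tert-butyldimethylsilyloxy)benzoic acid
Product: 20 (1S,4R,5S,6S)-4-hydroxy-10-oxodauc-8-en-6-yl 4-(tert-butyldimethylsilyloxy)benzoate
Conditions: DCC, DMAP (cat.), CH2Cl2, rt
Reagents that add atoms: none
Why: Steglich esterification acylates the secondary C6 hydroxyl group and not the hindered tertiary C4 hydroxyl group, and it proceeds with retention because the C6–O bond is not broken.

Step 12
Reactants: 20 (1S,4R,5S,6S)-4-hydroxy-10-oxodauc-8-en-6-yl 4-(tert-butyldimethylsilyloxy)benzoate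
Product: 21 (1S,4R,5S,6S)-4-hydroxy-10-oxodauc-8-en-6-yl 4-hydroxybenzoate (target)
Conditions: HF·pyridine, THF, 0 °C
Reagents that add atoms: none
Why: The phenolic silyl ether is cleaved fastest by HF·pyridine, and the non-basic medium avoids the vinylogous E1cB loss of the C6 aroyloxy group, so all four stereocentres remain as set.

Compound list
1 | hepta-1,6-dien-4-ol | C=CCC(O)CC=C | starting material
2 | tert-butyl(hepta-1,6-dien-4-yloxy)dimethylsilane | C=CCC(CC=C)O[Si](C)(C)C(C)(C)C | intermediate
3 | 4-(tert-butyldimethylsilyloxy)heptane-2,6-dione | CC(=O)CC(CC(C)=O)O[Si](C)(C)C(C)(C)C | intermediate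
4 | (S)-5-(tert-butyldimethylsilyloxy)-3-methylcyclohex-2-en-1-one | CC1=CC(=O)C[C@@H](O[Si](C)(C)C(C)(C)C)C1 | intermediate
5 | (S)-1-(tert-butyldimethylsilyloxy)-5-methyl-3-(trimethylsilyloxy)cyclohexa-2,4-diene | CC1=CC(O[Si](C)(C)C)=C[C@@H](O[Si](C)(C)C(C)(C)C)C1 | intermediate
6 | 1,1-dichloroethane | CC(Cl)Cl | starting material
7 | chlorocyclopropane: 7-chloro-4,7-dimethyl-1-(trimethylsilyloxy)bicyclo[4.1.0]hept-2-ene with the (S)-silyloxy carbon next to the ring-fusion CH (mixture at the three cyclopropane carbons) | CC1=CC2(O[Si](C)(C)C)C(C2(C)Cl)[C@@H](O[Si](C)(C)C(C)(C)C)C1 | intermediate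
8 | (S)-4-(tert-butyldimethylsilyloxy)-2,6-dimethylcyclohepta-2,6-dien-1-one | CC1=CC(=O)C(C)=C[C@@H](O[Si](C)(C)C(C)(C)C)C1 | intermediate
9 | diisopropylzinc | CC(C)[Zn]C(C)C | starting material
10 | carbon monoxide | [C-]#[O+] | starting material
11 | 1-[(1S,7S)-7-(tert-butyldimethylsilyloxy)-2,5-dimethyl-3-(trimethylsilyloxy)cyclohepta-2,4-dien-1-yl]-2-methylpropan-1-one | CC1=CC(O[Si](C)(C)C)=C(C)[C@H](C(=O)C(C)C)[C@@H](O[Si](C)(C)C(C)(C)C)C1 | intermediate
12 | diphenyl(vinyl)sulfonium trifluoromethanesulfonate | C=C[S+](c1ccccc1)c1ccccc1.[O-]S(=O)(=O)C(F)(F)F | starting material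
13 | caesium dienolate of the C10 ketone (C1=C10–O−), C5 isobutyryl, C6 silyloxy | CC1=CC([O-])=C(C)[C@H](C(=O)C(C)C)[C@@H](O[Si](C)(C)C(C)(C)C)C1.[Cs+] | intermediate
14 | sulfonium ylide: C1-quaternary enone carrying CH2–CH(−)–S(+)Ph2 (α) on C1 and isobutyryl (β) on C5 | CC1=CC(=O)[C@@](C)(C[CH-][S+](c2ccccc2)c2ccccc2)[C@H](C(=O)C(C)C)[C@@H](O[Si](C)(C)C(C)(C)C)C1 | intermediate
15 | (1S,3S,4R,5S,6S)-6-(tert-butyldimethylsilyloxy)-3,4-epoxydauc-8-en-10-one | CC1=CC(=O)[C@@]2(C)C[C@@H]3O[C@]3(C(C)C)[C@@H]2[C@@H](O[Si](C)(C)C(C)(C)C)C1 | intermediate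
16 | 6α-(tert-butyldimethylsilyloxy)dauc-8-ene-4β,10-diol (C10 epimers) | CC1=CC(O)[C@@]2(C)CC[C@@](O)(C(C)C)[C@@H]2[C@@H](O[Si](C)(C)C(C)(C)C)C1 | intermediate
17 | 4β-hydroxy-6α-(tert-butyldimethylsilyloxy)dauc-8-en-10-one | CC1=CC(=O)[C@@]2(C)CC[C@@](O)(C(C)C)[C@@H]2[C@@H](O[Si](C)(C)C(C)(C)C)C1 | intermediate
18 | 4β,6α-dihydroxydauc-8-en-10-one | CC1=CC(=O)[C@@]2(C)CC[C@@](O)(C(C)C)[C@@H]2[C@@H](O)C1 | intermediate
19 | 4-(tert-butyldimethylsilyloxy)benzoic acid | CC(C)(C)[Si](C)(C)Oc1ccc(cc1)C(=O)O | starting material
20 | (1S,4R,5S,6S)-4-hydroxy-10-oxodauc-8-en-6-yl 4-(tert-butyldimethylsilyloxy)benzoate | CC1=CC(=O)[C@@]2(C)CC[C@@](O)(C(C)C)[C@@H]2[C@@H](OC(=O)c2ccc(O[Si](C)(C)C(C)(C)C)cc2)C1 | intermediate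
21 | (1S,4R,5S,6S)-4-hydroxy-10-oxodauc-8-en-6-yl 4-hydroxybenzoate | CC1=CC(=O)[C@@]2(C)CC[C@@](O)(C(C)C)[C@@H]2[C@@H](OC(=O)c2ccc(O)cc2)C1 | target

Total step count: 12. Longest linear sequence: 12 steps (1 → 21).

Steps most likely to fail

Step 7 (proposed new method). The free dienolate may transfer a proton from C7 and then lose the C6 silyloxy group, it may be alkylated on oxygen, or the ylide may be protonated or decay before it reaches the hindered ketone. The fallback uses known chemistry, sets out from 11 and comes back at 17. The fluoride-released enolate is trapped with freshly prepared nitroethylene (enolate/nitroalkene Michael addition, anti to the C5 acyl group) to give the nitro diketone F1. A mild amine base closes C3–C4 by an intramolecular Henry reaction to give the nitro alcohol F2. Radical denitration with Bu3SnH/AIBN then gives 17, so that 15 and 16 are skipped.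

Step 6. Formation of the silyloxy-allyl-palladium species may be slow at the α-methylated enone, the isopropyl-palladium unit may isomerise by β-hydride elimination before CO insertion, or β-elimination of the silyloxy group may intervene. The fallback sets out from 8 and comes back at 17. The cuprate from 2-bromo-3-methylbut-1-ene (a masked isobutyryl group) is added to C5 anti to the silyloxy group, and the enolate is trapped in the same flask with nitroethylene (three-component enone coupling) to give the alkenyl nitro ketone F3. Selective ozonolysis of its electron-rich 1,1-disubstituted alkene gives the nitro diketone F1, which is carried on through the nitro alcohol F2 to 17 as described above.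

Step 5. The lithium carbenoid may add sluggishly to the hindered silyloxy alkene, and the heating needed for ring opening may trigger loss of silanol and drift towards the tropone. The fallback sets out from 5 and comes back at 8. Dibromocarbene (CHBr3, KOt-Bu) is added to give the dibromocyclopropane F4, which should open well below the temperature needed for the chloride to give the 2-bromo dienone F5. The C1 methyl group is then introduced by Stille coupling with Me4Sn (Pd catalysis) to give 8.

Further compounds
F1 | step 7 | nitro diketone: (4S,5S,6S)-5-(tert-butyldimethylsilyloxy)... ring named by locants as C1-(2-nitroethyl)-C1-methyl-C5-isobutyryl-C6-silyloxy cyclohept-8-en-10-one (C1 S, C5 S, C6 S) | CC1=CC(=O)[C@@](C)(CC[N+](=O)[O-])[C@H](C(=O)C(C)C)[C@@H](O[Si](C)(C)C(C)(C)C)C1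
F2 | step 7 | nitro alcohol: 4β-hydroxy-3-nitro-6α-(tert-butyldimethylsilyloxy)dauc-8-en-10-one (C3 epimers) | CC1=CC(=O)[C@@]2(C)CC([N+](=O)[O-])[C@@](O)(C(C)C)[C@@H]2[C@@H](O[Si](C)(C)C(C)(C)C)C1
F3 | step 6 | alkenyl nitro ketone: analogue of F1 with a 3-methylbut-1-en-2-yl group on C5 in place of isobutyryl | CC1=CC(=O)[C@@](C)(CC[N+](=O)[O-])[C@H](C(=C)C(C)C)[C@@H](O[Si](C)(C)C(C)(C)C)C1
F4 | step 5 | dibromocyclopropane: 7,7-dibromo analogue of 7 (no methyl on the cyclopropane) | CC1=CC2(O[Si](C)(C)C)C(C2(Br)Br)[C@@H](O[Si](C)(C)C(C)(C)C)C1
F5 | step 5 | (S)-2-bromo-4-(tert-butyldimethylsilyloxy)-6-methylcyclohepta-2,6-dien-1-one | CC1=CC(=O)C(Br)=C[C@@H](O[Si](C)(C)C(C)(C)C)C1
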